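The numbers in the tables stem from a simulated flask with constants of no real substance, and the scatter is random.

Turn the question round before reckoning any end value, and ask what had to be true for north to beat south-west.

all flasks: free catalyst 0.12 mM
- Monday's: substrate 6 mM; coupling partner 24 mM (fed, over 2.5 h); temperature 10 °C; run made earlier
- Sunday's: substrate 9 mM; coupling partner 24 mM (fed, over 2.5 h); temperature 21 °C; run made earlier
- north: substrate 12 mM; coupling partner 24.0 mM (fed, over 2.5 h); at 5 °C throughout; time 4.0 h
- south-west: substrate 12 mM; coupling partner 24.0 mM (fed, over 2.5 h); at 5 °C until 80 min, from then on at 25 °C; time 2.5 h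

- Monday's (time / h: target / %): 0.250: 0; 0.333: 4; 0.500: 5; 0.833: 12; 1.33: 24; 2.00: 36; 3.00: 56
- Sunday's (time / min: target / %): 5.00: 1; 15.0: 2; 25.0: 4; 40.0: 12; 50.0: 17; 60.0: 23; 80.0: 33

(standard deviation of a reading: 2 percentage points)



1. which of the two ends with the higher amount of target, in percent of the substrate charged ("neither" if they lie within 2 percentage points) (north / south-west / neither)
2. target at the end, in percent of the substrate charged, north
3. target at the end, in percent of the substrate charged, south-west

The two flasks ran alike up to 80 min; after that north had 2.67 h at 5 °C and south-west 1.17 h at 25 °C. I froze the rate of rise of c(target) in each stretch, since Monday's run climbed steadily at 1.22 mM h⁻¹ between 0.833 h and 3.00 h, and Sunday's at 2.84 mM h⁻¹ between 40.0 min and 80.0 min. The cold rate then cancelled, and in this reckoning, with each rate held constant through its stretch, south-west drew level once its warm rate was 2.29 times the cold one: this is the break-even ratio, north's time after the change divided by south-west's. Taking each degree to multiply the rate equally, I found that north needed Sunday's rate to be less than 1.58 times Monday's. The readings gave 2.33, though the two runs differ in substrate and each reading scatters by 2 percentage points. Carried from the step 10 °C to 21 °C over to the step 5 °C to 25 °C, that reading made the warm rate 4.64 times the cold one, twice the break-even ratio, so I committed to south-west.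

The forecast named south-west, with 25% for north (range 19% to 33%) and 43% for south-west (range 31% to 53%), “assuming the catalyst survives at 25 °C”. The flasks gave 40.0% for north and 51.7% for south-west, so south-west ended higher.

    substrate + free catalyst → catalyst intermediate A (k = 3980 M⁻¹ h⁻¹, Ea = 43.0 kJ mol⁻¹)
    catalyst intermediate B → released group + catalyst intermediate C (k = 40.8 h⁻¹, Ea = 87.0 kJ mol⁻¹)
    coupling partner + catalyst intermediate A → catalyst intermediate B (k = 2430 M⁻¹ h⁻¹, Ea = 41.0 kJ mol⁻¹)
    catalyst intermediate C ⇌ free catalyst + target (K = 0.00954 M, k = 333 h⁻¹, Ea = 79.0 kJ mol⁻¹, ΔH = −24.0 kJ mol⁻¹)
    (constants at 5 °C)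

South-west held 9.85% of target at the change, as north did on the same course, and from there south-west gained on average per hour 3.17 times what north gained, above the break-even 2.29. In south-west's warm stretch, with coupling partner still being fed, released group rose from 1.19 mM to 6.25 mM and catalyst intermediate C from 6.56% to 43.6% of the catalyst charged, at the end a bigger share than free catalyst with 32.8%. Run on to north's 4.0 h, the south-west recipe had a break-even ratio of 1.00 and ended at 77.3%, its gain since the change 2.24 times north's.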